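Put the same charge through four vessels on paper before you choose one.

| flask | starting material | reagent | free catalyst | added ligand | remark | time |
|---|---|---|---|---|---|---|
| alpha | 0.25 M | 0.375 M | 2 mM | 3.9 mM | run made earlier |  |
| epsilon | 0.25 M | 0.375 M | 2 mM | 5.5 mM | run made earlier |  |
| eta | 0.25 M | 0.375 M | 2 mM | 8.6 mM | run made earlier |  |
| zeta | 0.12 M | 0.375 M | 2 mM | 3.9 mM | run made earlier |  |
| green | 0.25 M | 0.375 M | 2.0 mM | 3.9 mM | a single well-mixed tank run continuously and read at steady state, 12 h in it on average |  |
| grey | 0.25 M (fed, over 12.0 h) | 0.375 M | 2.0 mM | 3.9 mM | all but starting material at the start; starting material goes in evenly over 12.0 h, the run ends at 12 h | 12 h |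
| amber | 0.25 M | 0.375 M (fed, over 12.0 h) | 2.0 mM | 3.9 mM | all but reagent at the start; reagent goes in evenly over 12.0 h, the run ends at 12 h | 12 h |
| ochre | 0.25 M | 0.375 M | 2.0 mM | 3.9 mM | everything together in a closed stirred flask, run for 12 h | 12 h |

| run | time / h | target / % |
|---|---|---|
| alpha | 0.500 | 2.1 |
| alpha | 1.00 | 6.8 |
| alpha | 2.00 | 18.2 |
| alpha | 4.00 | 35.4 |
| alpha | 8.00 | 60.1 |
| epsilon | 1.33 | 6.6 |
| epsilon | 4.00 | 27.8 |
| epsilon | 6.00 | 39.8 |
| epsilon | 10.0 | 57.8 |
| epsilon | 15.0 | 72.1 |
| eta | 3.00 | 11.5 |
| eta | 6.00 | 26.9 |
| eta | 8.00 | 36.1 |
| eta | 12.0 | 49.7 |
| eta | 15.0 | 57.1 |
| zeta | 1.33 | 10.6 |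
| zeta | 4.00 | 36.6 |
| zeta | 6.00 | 51.2 |
| zeta | 10.0 | 71.7 |
| zeta | 15.0 | 85.6 |

(readings scatter by 0.5 percentage points)

- the stated concentrations are those of everything mixed, before any reaction; amounts are the same in each set-up
- the numbers in the tables scatter by 0.5 percentage points (one standard deviation)
- candidate steps: starting material + free catalyst -> free catalyst + open intermediate; free catalyst + open intermediate <-> catalyst intermediate; reagent + catalyst intermediate -> free catalyst + target; free catalyst + added ligand <-> idle complex
- the feed brings no volume worth counting
- the earlier runs were made in a closed, stirred flask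

- the set-up with the highest amount of target at the outlet or at the end, in percent of the starting material put in ("none" if the first two lie within 2 percentage points) (green / grey / amber / ochre / none)
- amount of target at the outlet or at the end, in percent of the starting material put in, green
- amount of target at the outlet or at the end, in percent of the starting material put in, grey
- amount of target at the outlet or at the end, in percent of the starting material put in, amber
- amount of target at the outlet or at the end, in percent of the starting material put in, ochre

Two chemists argue over this charge. The first takes equal set-ups as the zero of the scale. The catalyst and the 12 h are common to them, and zeta, with [starting material] halved, read 36.6 % at 4.00 h against alpha's 35.4 %. So, the first says, feeding costs nothing, each set-up lands near ochre, and the answer is "none".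

The second reads the same pair the other way: a percent curve that ignores the charge is a pseudo-first-order clock, and a clock runs separately for each portion. Call k the share of what is not yet target that becomes target per hour, read from alpha between 4.00 h and 8.00 h: 0.120 /h. Over the run, k times the time is 1.45.

I reckon with the second. Carrying alpha on from its last reading leaves 24.6 % undone in ochre. Green's tank leaves one over one plus kT undone, so its target is 59.1 %. Grey's even feed averages the clock over portions of every age up to 12.0 h, which leaves 52.9 % undone. That puts ochre's target 28 percentage points above grey's, against a margin of 2 points. For amber the clock gives me no number.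

The forecast takes the second side: 75.5 % for ochre, with “extrapolating alpha to 12 h gives about 75%”, 58 % for green, 48 % for grey, 65 % for amber, and ochre as best. Its green stands below my bare clock.

The flask gives 56.3 % for green, 45.4 % for grey, 61.3 % for amber and 74.5 % for ochre, so ochre is best, by 13 points over amber.

    starting material + free catalyst → free catalyst + open intermediate (k = 50.0 /M/min)
    free catalyst + open intermediate ⇌ catalyst intermediate (K = 5.90 /M, k = 3.80 /M/min)
    reagent + catalyst intermediate → free catalyst + target (k = 9.00 /M/min)
    free catalyst + added ligand ⇌ idle complex, settled at all times (K = 680 /M)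

At 12.0 h ochre holds 0 % of starting material and 25.4 % of open intermediate, against the clock's 24.6 % undone. In grey the clock's 52.9 % undone meets 50.5 % of open intermediate plus 4.13 % of starting material, together 54.6 %. Grey, amber and ochre do come level as the first chemist said, but at 120 h, ten times the run, where they read >99.9 %, >99.9 % and >99.9 %.

The earlier runs and the new flask were generated by integration for an exercise, and the scatter is random.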